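**Retrosynthetic overview**
- The target is a central ring B (B1/B4 aryloxy, B2/B5 OH, B3/B6 Br) carrying two identical outer rings A and C (2,3,5-tribromo-4-hydroxyphenoxy). All three rings are bought as benzene rings and none is constructed.
- The six outer C–Br bonds are made last, by phenol-directed bromination after the outer methyl ethers are cleaved. The central hydroquinone is masked as its diacetate against oxidation by Br2.
- The key disconnection is the two C–O bonds at B2 and B5. Each of these carbons lies between a bromine-bearing carbon (B3, B6) and an aryloxy-bearing carbon (B1, B4), so in a 1,4-dibromo-2,5-bis(aryloxy)benzene their C–H bonds are the only ones flanked by two acidifying groups. A twofold amide-base metalation, borate trapping and C–B to C–O oxidation places both hydroxyls.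
- The precursor comes from a twofold SNAr of 1,4-dibromo-2,5-difluorobenzene with 4-methoxyphenol, which forms the B1–O and B4–O ether bonds.

Key step: step 2

Remark on the chemistry: the target has no stereocentre and the diaryl ether axes are taken to rotate freely, so no stereocontrol is required; LiTMP is taken as the commercial reagent.

**Route**

Step 1
Reactants: 1 1,4-dibromo-2,5-difluorobenzene; 2 4-methoxyphenol (2.4 equiv)
Product: 3 1,4-dibromo-2,5-bis(4-methoxyphenoxy)benzene
Conditions: Cs2CO3 (3 equiv), DMSO, 130 °C, argon
Reagents that add atoms: none
Why: Twofold nucleophilic aromatic substitution (SNAr), in which the phenoxide adds at the fluorine-bearing carbons, the anionic intermediate is stabilised inductively by the ring bromines, and fluoride leaves much faster than bromide, so both C–Br bonds should be kept.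

Step 2
Reactants: 3 1,4-dibromo-2,5-bis(4-methoxyphenoxy)benzene
Product: 5 2,5-dibromo-3,6-bis(4-methoxyphenoxy)benzene-1,4-diol, via dilithium bis(triisopropoxyborate) 4 (not isolated)
Conditions: B(OiPr)3 (5 equiv), LiTMP (4 equiv, added slowly to 3 and the borate), THF, −78 → −50 °C; then AcOH, 30% aq. H2O2, 0 °C → rt
Reagents that add atoms: hydrogen peroxide, OO (the two new hydroxyl oxygens of 5); triisopropyl borate, CC(C)OB(OC(C)C)OC(C)C (boron and isopropoxy groups of intermediate 4 only)
Why: LiTMP, which is too hindered to consume the borate quickly at −78 °C, should remove the B2 proton of 3 (acidified inductively by the B3 bromine and the B1 aryloxy oxygen), and the B(OiPr)3 already present should capture the 2-bromoaryllithium as a borate before it can expel LiBr to an aryne or let bromine migrate; the B5 proton then reacts in the same way to give 4. Acidification releases the bis(boronic ester), H2O2 adds to each boron, and the aryl group shifts from boron to oxygen at the same ring carbon, so that hydrolysis frees the B2–O and B5–O phenols. The closest known reaction type is amide-base ortho-metalation of bromoarenes between the halogen and an oxygen or fluorine substituent with in situ borate quench, followed by peroxide oxidation of the arylboronate to the phenol. No ring is closed and no stereocentre is formed. The selectivity needed is site selectivity among the ten aromatic protons: only B2–H and B5–H sit between two acidifying groups, whereas every proton of the two anisyl rings is next to one oxygen only and should not be removed by LiTMP at this temperature. The excess of base and borate is meant to drive the second metalation, which is expected to be slower because the first borate group is anionic.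

Step 3
Reactants: 5 2,5-dibromo-3,6-bis(4-methoxyphenoxy)benzene-1,4-diol
Product: 6 2,5-dibromo-3,6-bis(4-methoxyphenoxy)-1,4-phenylene diacetate
Conditions: Ac2O, pyridine, DMAP (cat.), CH2Cl2, rt
Reagents that add atoms: acetic anhydride, CC(=O)OC(C)=O
Why: DMAP-catalysed O-acylation of the two acidic central phenols, which masks the hydroquinone of ring B against oxidation to the quinone by Br2 in step 5.

Step 4
Reactants: 6 2,5-dibromo-3,6-bis(4-methoxyphenoxy)-1,4-phenylene diacetate
Product: 7 2,5-dibromo-3,6-bis(4-hydroxyphenoxy)-1,4-phenylene diacetate
Conditions: BBr3 (5 equiv), CH2Cl2, −78 → 0 °C; ice-water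
Reagents that add atoms: none
Why: Lewis-acid ether cleavage, in which BBr3 binds the most basic oxygens (the two anisole oxygens) and bromide attacks the methyl groups by SN2, while the diaryl ethers cannot be cleaved this way and the less basic aryl acetates should survive at low temperature.

Step 5
Reactants: 7 2,5-dibromo-3,6-bis(4-hydroxyphenoxy)-1,4-phenylene diacetate
Product: 8 2,5-dibromo-3,6-bis(2,3,5-tribromo-4-hydroxyphenoxy)-1,4-phenylene diacetate
Conditions: Br2 (6.1 equiv), anhydrous AcOH, rt → 50 °C, dark; aq. NaHSO3 quench
Reagents that add atoms: bromine, BrBr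
Why: Electrophilic aromatic bromination, in which each free phenol directs two bromines to its ortho positions and the third can only enter one of the two equivalent positions ortho to the ether oxygen, while the fourth is slowed by the extra bromine and by the twist it imposes on the ether, and the fully substituted, acetylated ring B is inert.

Step 6
Reactants: 8 2,5-dibromo-3,6-bis(2,3,5-tribromo-4-hydroxyphenoxy)-1,4-phenylene diacetate
Product: 9 2,5-dibromo-3,6-bis(2,3,5-tribromo-4-hydroxyphenoxy)benzene-1,4-diol
Conditions: N2H4·H2O (4 equiv), THF/MeOH, 0 °C → rt, argon; then 1 M HCl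
Reagents that add atoms: none
Why: Hydrazinolysis (nucleophilic acyl substitution) of the two electron-poor aryl acetates, which are good leaving groups, in a reducing medium that keeps the freed hydroquinone from air oxidation and leaves the aryl bromides untouched.

**Compound list**
1 | 1,4-dibromo-2,5-difluorobenzene | Fc1cc(Br)c(F)cc1Br | starting material
2 | 4-methoxyphenol | COc1ccc(O)cc1 | starting material
3 | 1,4-dibromo-2,5-bis(4-methoxyphenoxy)benzene | COc1ccc(Oc2cc(Br)c(Oc3ccc(OC)cc3)cc2Br)cc1 | intermediate
4 | dilithium [2,5-dibromo-3,6-bis(4-methoxyphenoxy)-1,4-phenylene]bis(triisopropoxyborate) | [Li+].[Li+].COc1ccc(Oc2c([B-](OC(C)C)(OC(C)C)OC(C)C)c(Br)c(Oc3ccc(OC)cc3)c([B-](OC(C)C)(OC(C)C)OC(C)C)c2Br)cc1 | intermediate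
5 | 2,5-dibromo-3,6-bis(4-methoxyphenoxy)benzene-1,4-diol | COc1ccc(Oc2c(O)c(Br)c(Oc3ccc(OC)cc3)c(O)c2Br)cc1 | intermediate
6 | 2,5-dibromo-3,6-bis(4-methoxyphenoxy)-1,4-phenylene diacetate | COc1ccc(Oc2c(OC(C)=O)c(Br)c(Oc3ccc(OC)cc3)c(OC(C)=O)c2Br)cc1 | intermediate
7 | 2,5-dibromo-3,6-bis(4-hydroxyphenoxy)-1,4-phenylene diacetate | Oc1ccc(Oc2c(OC(C)=O)c(Br)c(Oc3ccc(O)cc3)c(OC(C)=O)c2Br)cc1 | intermediate
8 | 2,5-dibromo-3,6-bis(2,3,5-tribromo-4-hydroxyphenoxy)-1,4-phenylene diacetate | Oc1c(Br)cc(Oc2c(OC(C)=O)c(Br)c(Oc3cc(Br)c(O)c(Br)c3Br)c(OC(C)=O)c2Br)c(Br)c1Br | intermediate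
9 | 2,5-dibromo-3,6-bis(2,3,5-tribromo-4-hydroxyphenoxy)benzene-1,4-diol | Oc1c(Br)cc(Oc2c(O)c(Br)c(Oc3cc(Br)c(O)c(Br)c3Br)c(O)c2Br)c(Br)c1Br | target

**Step count**
Total steps: 6. Longest linear sequence: 6 (from 1 to 9).

**Steps most likely to fail**

Step 2. The sequence may stall after the first borylation, because the anionic borate lowers the acidity of the remaining proton. The aryllithium may lose LiBr to an aryne or let bromine migrate if it outlives trapping. The hindered boronate may protodeboronate before oxidation, and the product hydroquinone may be over-oxidised to the quinone (a Na2S2O4 wash at work-up would reverse this last fault). The fallback takes the B2 and B5 oxygens from a quinone instead of from C–H metalation; it sets out from 4-methoxyphenol 2 and returns at 5. Commercial tetrabromo-1,4-benzoquinone (bromanil, O=C1C(Br)=C(Br)C(=O)C(Br)=C1Br) would be treated with two equivalents of 2 and K2CO3 in MeCN at 0 °C. Twofold addition–elimination on tetrahalobenzoquinones is known to stop at the 2,5-bis(aryloxy)-3,6-dihalo stage, because each aryloxy group deactivates the neighbouring position as a vinylogous ester. This should give 2,5-dibromo-3,6-bis(4-methoxyphenoxy)cyclohexa-2,5-diene-1,4-dione F1. Reduction with aqueous Na2S2O4 in EtOAc should then give 5.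

Step 5. Bromination may stop short of, or run past, three bromines per outer ring and give mixtures that are hard to separate. Ipso attack para to the hydroxyl may also cleave the ether oxidatively if water is present. The fallback replaces the single sixfold bromination by two separately controlled halogenations; it sets out from 7 and returns at 8. NBS (4 equiv) in MeCN at 0 °C should brominate only the positions ortho to the free phenols and give 2,5-dibromo-3,6-bis(3,5-dibromo-4-hydroxyphenoxy)-1,4-phenylene diacetate F2, which would be isolated and purified. One further bromine per ring would then be introduced with exactly 2.0 equivalents of a standardised Br2 solution in anhydrous AcOH, added slowly at rt, to give 8.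

Step 4. The central acetates may be partly lost under BBr3 or during the acidic work-up, which would expose the hydroquinone of ring B to Br2 in step 5. The fallback gives up protection and uses the quinone oxidation level of ring B as the mask; it sets out from 5 and returns at 9. BBr3 in CH2Cl2 would demethylate 5 directly to 2,5-dibromo-3,6-bis(4-hydroxyphenoxy)benzene-1,4-diol F3. Br2 (7 equiv) in anhydrous AcOH should then oxidise ring B to the quinone and brominate rings A and C three times each, giving 2,5-dibromo-3,6-bis(2,3,5-tribromo-4-hydroxyphenoxy)cyclohexa-2,5-diene-1,4-dione F4. Reduction with aqueous Na2S2O4 in THF should return the hydroquinone 9.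

Further compounds
F1 | step 2 | 2,5-dibromo-3,6-bis(4-methoxyphenoxy)cyclohexa-2,5-diene-1,4-dione | COc1ccc(OC2=C(Br)C(=O)C(Oc3ccc(OC)cc3)=C(Br)C2=O)cc1
F2 | step 5 | 2,5-dibromo-3,6-bis(3,5-dibromo-4-hydroxyphenoxy)-1,4-phenylene diacetate | Oc1c(Br)cc(Oc2c(OC(C)=O)c(Br)c(Oc3cc(Br)c(O)c(Br)c3)c(OC(C)=O)c2Br)cc1Br
F3 | step 4 | 2,5-dibromo-3,6-bis(4-hydroxyphenoxy)benzene-1,4-diol | Oc1ccc(Oc2c(O)c(Br)c(Oc3ccc(O)cc3)c(O)c2Br)cc1
F4 | step 4 | 2,5-dibromo-3,6-bis(2,3,5-tribromo-4-hydroxyphenoxy)cyclohexa-2,5-diene-1,4-dione | Oc1c(Br)cc(OC2=C(Br)C(=O)C(Oc3cc(Br)c(O)c(Br)c3Br)=C(Br)C2=O)c(Br)c1Br
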